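At the late end of the runs, the last readings already showed the balance: at 80.0 min the red run held 62.8 % product and 39.1 % substrate, which together make up the charge within the scatter. So I followed one substrate molecule through a single fork, turn now or wait.

| flask | substrate | remark | time |
|---|---|---|---|
| red | 4.8 mM | run made earlier |  |
| blue | 9.1 mM | run made earlier |  |
| green | 19 mM | run made earlier |  |
| Tuesday's | 4.0 mM |  | 2.0 h |
| Wednesday's | 25 mM |  | 2.0 h |
| Sunday's | 20 mM |  | 2.0 h |
| Monday's | 6.0 mM |  | 2.0 h |
| Thursday's | 12 mM |  | 2.0 h |

- red (time / min: product / %, substrate / %): 6.00: 5.7, 93.9; 12.0: 12.7, 88.5; 25.0: 22.5, 77.2; 40.0: 34.4, 64.3; 80.0: 62.8, 39.1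
- blue (time / min: product / %, substrate / %): 8.00: 6.6, 93.7; 20.0: 13.9, 86.6; 40.0: 26.5, 74.6; 60.0: 36.3, 63.1; 80.0: 46.6, 53.3
- green (time / min: product / %, substrate / %): 6.00: 4.1, 98.4; 12.0: 5.2, 94.5; 25.0: 9.5, 89.1; 40.0: 16.2, 85.5; 80.0: 29.4, 69.4

(standard deviation of a reading: 1 percentage point)



- ranking by amount of product, in percent of the substrate charged, from high to low, at 2.0 h (Tuesday's / Wednesday's / Sunday's / Monday's / Thursday's)
- the amount of product, in percent of the substrate charged of the flask you put first, at 2.0 h
- the amount of product, in percent of the substrate charged of the flask you put last, at 2.0 h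

I turned the question round. For the large charges to finish on top, a molecule's chance per minute would have to rise with the charge, so product in mM would have to grow by a larger factor than the charge. From red to green the charge grew by a factor of 3.96, but product at 80.0 min grew by 1.85, which is less, so that chance fell. This is saturation kinetics. For a charge C, with V the ceiling rate and K the concentration at which the rate is half of V, the time to convert a fraction x is

t(x) = (C·x + K·ln(1/(1−x)))/V

I averaged product and lost substrate at the last readings, giving x = 61.9 % for red and 30.0 % for green. Both runs share that time, so their difference gives K and red then gives V: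

K = 4.50 mM, V = 0.0913 mM min⁻¹

The blue run, not used here, gives V = 0.0884 mM min⁻¹. I carried the time to half conversion, the flask's half-life, which here grows with the charge:

t½ = (0.5·C + K·ln(2))/V

Tuesday's: 0.934 h. Wednesday's: 2.85 h.

Against 2.0 h, Tuesday's should pass half and Wednesday's should fall short. The opposite order needs a ratio of these half-lives below 1, and it stood at 3.05. At fixed K and V, t(x) rises with C, so I ranked the flasks by charge, lowest first.

The forecast gave Tuesday's > Monday's > Thursday's > Sunday's > Wednesday's, with 81 % and 36 %, noting that “Percent conversion falls as the charge rises”. Its order matched mine; my half-lives gave no percentages.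

The flasks gave Tuesday's > Monday's > Thursday's > Sunday's > Wednesday's, with 80.6 % in Tuesday's and 36.4 % in Wednesday's, so the forecast held.

    substrate → product, rate k1*[substrate]/(1 + ([substrate]/sat1)) (4.94 mM, k = 0.0191 min⁻¹)

Wednesday's still held 63.6 % substrate at 2.00 h, so I took its neighbour, the same flask left until 5.0 h. My half-life of 2.85 h put the even point inside that time, and substrate and product in fact stood equal at 2.81 h. Asked for the product that neighbour reached, t(x) gives 5.03 h for 80.7 %. At 5.0 h the neighbour held 80.7 % product and 19.3 % substrate.

Readings and results come from a simulation for an exercise.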